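**Retrosynthetic overview**

1. The target is reached from its bis(methoxymethyl) ether by acetal hydrolysis in the last step; everything else is in place after the key step.
2. Key disconnection: the bond from the exocyclic methine carbon to C6 of the chroman (Mizoroki–Heck arylation) and, in the same flask, the C3–C4 bond of the furanone (Dieckmann condensation). This leaves (R)-6-iodo-2,2-dimethylchroman-3-ol and an acyclic methyl 2-(arylacetoxy)acrylate.
3. Enabling feature: furanone ring atom C5 carries the ring oxygen O1, ring carbon C4 and the exocyclic =CH. O1–C5(=CH2)–C4 is therefore the enol ester of methyl pyruvate: its CH2 terminus accepts the aryl group, and its ester carbon sits 1,5 to the arylacetyl CH2 that becomes C3.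
4. Chroman half: 2,2-dimethyl-2H-chromene, Jacobsen epoxidation (sets C3), hydride opening at C4, iodination at C6.
5. Hydroquinone half: 2,5-dibromohydroquinone, MOM protection, Br/Li exchange and prenylation, palladium-catalysed Reformatsky arylation, saponification, esterification with methyl 3-chlorolactate and loss of HCl. Ring order: both benzene rings and the pyran ring are bought; the furanone ring is closed last, in the key step.

Key step: step 9

Assumption: bromo(2-ethoxy-2-oxoethyl)zinc (as a THF solution) and racemic methyl 3-chloro-2-hydroxypropanoate are taken as purchasable reagents.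

**Route**

Step 1
Reactants: 1 2,2-dimethyl-2H-chromene
Product: 2 (1aR,7bR)-2,2-dimethyl-1a,7b-dihydro-2H-oxireno[2,3-c]chromene, i.e. (3R,4R)-3,4-epoxy-2,2-dimethylchroman
Conditions: (R,R)-(salen)MnCl (3 mol%; salen = dianion of N,N'-bis(3,5-di-tert-butylsalicylidene)cyclohexane-1,2-diamine, trivalent manganese), 4-phenylpyridine N-oxide, aq. NaOCl (pH 11.3), CH2Cl2, 0 °C
Reagents that add atoms: sodium hypochlorite, [Na+].[O-]Cl
Why: Jacobsen asymmetric epoxidation of a cis-disubstituted conjugated olefin of the 2,2-dimethylchromene class, for which these catalysts are most face-selective; the (R,R)-catalyst should deliver oxygen to the face that gives the (3R,4R)-epoxide, which fixes the future C3 stereocentre.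

Step 2
Reactants: 2 (3R,4R)-3,4-epoxy-2,2-dimethylchroman
Product: 3 (3R)-2,2-dimethyl-3,4-dihydro-2H-chromen-3-ol
Conditions: LiAlH4, THF, 0 °C → rt; aqueous work-up
Reagents that add atoms: none
Why: Hydride should open the epoxide by SN2 attack at the benzylic C4, because C3 is shielded by the adjacent quaternary C2, so the C3–O bond is not touched and the R configuration is kept.

Step 3
Reactants: 3 (3R)-2,2-dimethyl-3,4-dihydro-2H-chromen-3-ol
Product: 4 (3R)-6-iodo-2,2-dimethyl-3,4-dihydro-2H-chromen-3-ol
Conditions: N-iodosuccinimide, TFA (cat.), MeCN, 0 °C → rt, dark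
Reagents that add atoms: N-iodosuccinimide, O=C1CCC(=O)N1I
Why: Electrophilic aromatic iodination should occur para to the ring oxygen (C6), the most activated and least hindered position of a chroman; the stereocentre is not involved.

Step 4
Reactants: 5 2,5-dibromobenzene-1,4-diol
Product: 6 1,4-dibromo-2,5-bis(methoxymethoxy)benzene
Conditions: MOMCl, i-Pr2NEt, CH2Cl2, 0 °C → rt
Reagents that add atoms: chloromethyl methyl ether, COCCl
Why: O-Alkylation of both phenols gives base-stable acetals that tolerate the organolithium, organozinc and alkoxide steps that follow.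

Step 5
Reactants: 6 1,4-dibromo-2,5-bis(methoxymethoxy)benzene; 7 1-bromo-3-methylbut-2-ene (prenyl bromide)
Product: 9 1-bromo-2,5-bis(methoxymethoxy)-4-(3-methylbut-2-en-1-yl)benzene, via aryllithium 8 (not isolated)
Conditions: n-BuLi (1.0 equiv), THF, −78 °C; then CuBr·SMe2 (0.2 equiv), 7, −78 → 0 °C
Reagents that add atoms: none
Why: Bromine–lithium exchange should stop after one bromine because the aryllithium resists a second exchange, and copper-catalysed SN2 allylation at the unhindered CH2 of prenyl bromide gives the linear prenyl arene.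

Step 6
Reactants: 9 1-bromo-2,5-bis(methoxymethoxy)-4-(3-methylbut-2-en-1-yl)benzene; 10 bromo(2-ethoxy-2-oxoethyl)zinc (Reformatsky reagent)
Product: 11 ethyl 2-[2,5-bis(methoxymethoxy)-4-(3-methylbut-2-en-1-yl)phenyl]acetate
Conditions: 10 (0.5 M in THF, 1.5 equiv), Pd2(dba)3 (2 mol%), XPhos (8 mol%), THF, 60 °C
Reagents that add atoms: none
Why: Negishi-type palladium-catalysed coupling of a Reformatsky reagent with an aryl bromide (ester α-arylation) works on electron-rich, ortho-alkoxy bromides and leaves acetals and the trisubstituted olefin alone.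

Step 7
Reactants: 11 ethyl 2-[2,5-bis(methoxymethoxy)-4-(3-methylbut-2-en-1-yl)phenyl]acetate
Product: 12 2-[2,5-bis(methoxymethoxy)-4-(3-methylbut-2-en-1-yl)phenyl]acetic acid
Conditions: LiOH·H2O, THF–H2O, rt; then 1 M HCl to pH 4, 0 °C
Reagents that add atoms: lithium hydroxide (its oxygen becomes the carboxyl OH), [Li+].[OH-]
Why: Saponification of an unhindered ethyl ester; the MOM ethers and the prenyl group are stable to hydroxide and to brief cold acidification.

Step 8
Reactants: 12 2-[2,5-bis(methoxymethoxy)-4-(3-methylbut-2-en-1-yl)phenyl]acetic acid; 13 methyl 3-chloro-2-hydroxypropanoate (racemic)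
Product: 15 methyl 2-({[2,5-bis(methoxymethoxy)-4-(3-methylbut-2-en-1-yl)phenyl]acetyl}oxy)prop-2-enoate, via chloro ester 14 (not isolated)
Conditions: EDC·HCl, DMAP (0.1 equiv), CH2Cl2, 0 °C → rt; then Et3N (3 equiv), rt
Reagents that add atoms: none
Why: Steglich esterification of the α-hydroxy ester is followed by E1cB loss of HCl, since the α-hydrogen is flanked by the ester and the acyloxy group (the same dehydrohalogenation that turns β-chloroalanine derivatives into dehydroalanines); the stereocentre of 13 is destroyed, so the racemate suffices.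

Step 9
Reactants: 15 methyl 2-({[2,5-bis(methoxymethoxy)-4-(3-methylbut-2-en-1-yl)phenyl]acetyl}oxy)prop-2-enoate; 4 (3R)-6-iodo-2,2-dimethyl-3,4-dihydro-2H-chromen-3-ol
Product: 17 (5Z)-3-[2,5-bis(methoxymethoxy)-4-(3-methylbut-2-en-1-yl)phenyl]-4-hydroxy-5-{[(3R)-3-hydroxy-2,2-dimethyl-3,4-dihydro-2H-chromen-6-yl]methylidene}furan-2(5H)-one, via Heck enol ester 16 (not isolated)
Conditions: Pd(OAc)2 (5 mol%), n-Bu4NCl, NaHCO3, 4 Å MS, DMF, 70 °C; then 0 °C, KOt-Bu (excess, in THF), 0 °C → rt; cold 1 M HCl work-up
Reagents that add atoms: none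
Why: Oxidative addition of iodide 4 to zerovalent palladium, syn-carbopalladation of the 1,1-disubstituted captodative olefin of 15 with the aryl group going to the unsubstituted CH2 carbon, and syn β-hydride elimination should give enol ester 16; tert-butoxide then deprotonates the arylacetyl CH2 and the enolate closes onto the methyl ester carbonyl (Dieckmann condensation) with loss of methoxide. The closest known reaction types are the Mizoroki–Heck arylation of 2-acetamido- and 2-acyloxyacrylates under ligand-free phase-transfer conditions and the Dieckmann cyclisation of 3-aryl-2-(arylacetoxy)acrylates to pulvinones. The furanone ring closes by a 5-exo-trig C-acylation that forms C3–C4. No stereocentre is created; the Z geometry of the exocyclic double bond is set in the β-hydride elimination, which should pass through the rotamer that places the aryl group anti to the ester and syn to the acyloxy oxygen, as with dehydroamino esters, and Z is also the more stable pulvinone geometry if the base equilibrates the tetronate. The step needs arylation only at the acrylate CH2 (the trisubstituted prenyl olefin is inert to carbopalladation, and the quaternary alkylpalladium has β-hydrogens only on the new benzylic CH2), and it needs the enol ester to survive until arylation is complete, which the weak, insoluble NaHCO3 should secure before KOt-Bu is added. The tetronate anion is the thermodynamic sink that drives ring closure, and the MOM ethers, the prenyl group and the secondary alcohol are stable to both stages.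

Step 10
Reactants: 17 (5Z)-3-[2,5-bis(methoxymethoxy)-4-(3-methylbut-2-en-1-yl)phenyl]-4-hydroxy-5-{[(3R)-3-hydroxy-2,2-dimethyl-3,4-dihydro-2H-chromen-6-yl]methylidene}furan-2(5H)-one
Product: 18 (5Z)-3-[2,5-dihydroxy-4-(3-methylbut-2-en-1-yl)phenyl]-4-hydroxy-5-{[(3R)-3-hydroxy-2,2-dimethyl-3,4-dihydro-2H-chromen-6-yl]methylidene}furan-2(5H)-one (CNP0540639.1)
Conditions: 3 M aq. HCl, THF, 40 °C, argon
Reagents that add atoms: none
Why: Acid hydrolysis of the two aryl MOM acetals, run dilute and aqueous so that protonation of the prenyl olefin (and its cyclisation onto the neighbouring phenol) and enol-ether formation at the tetronic acid stay slow; the stereocentre and the Z enol lactone are not affected.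

**Compound list**

1 | 2,2-dimethyl-2H-chromene | CC1(C)C=Cc2ccccc2O1 | starting material
2 | (1aR,7bR)-2,2-dimethyl-1a,7b-dihydro-2H-oxireno[2,3-c]chromene | CC1(C)Oc2ccccc2[C@H]3O[C@@H]13 | intermediate
3 | (3R)-2,2-dimethyl-3,4-dihydro-2H-chromen-3-ol | c1ccc2c(c1)C[C@@H](O)C(C)(C)O2 | intermediate
4 | (3R)-6-iodo-2,2-dimethyl-3,4-dihydro-2H-chromen-3-ol | Ic1ccc2c(c1)C[C@@H](O)C(C)(C)O2 | intermediate
5 | 2,5-dibromobenzene-1,4-diol | Oc1cc(Br)c(O)cc1Br | starting material
6 | 1,4-dibromo-2,5-bis(methoxymethoxy)benzene | COCOc1cc(Br)c(OCOC)cc1Br | intermediate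
7 | 1-bromo-3-methylbut-2-ene (prenyl bromide) | CC(C)=CCBr | starting material
8 | [4-bromo-2,5-bis(methoxymethoxy)phenyl]lithium | [Li]c1cc(OCOC)c(Br)cc1OCOC | intermediate
9 | 1-bromo-2,5-bis(methoxymethoxy)-4-(3-methylbut-2-en-1-yl)benzene | CC(C)=CCc1cc(OCOC)c(Br)cc1OCOC | intermediate
10 | bromo(2-ethoxy-2-oxoethyl)zinc | CCOC(=O)C[Zn]Br | starting material
11 | ethyl 2-[2,5-bis(methoxymethoxy)-4-(3-methylbut-2-en-1-yl)phenyl]acetate | CC(C)=CCc1cc(OCOC)c(CC(=O)OCC)cc1OCOC | intermediate
12 | 2-[2,5-bis(methoxymethoxy)-4-(3-methylbut-2-en-1-yl)phenyl]acetic acid | CC(C)=CCc1cc(OCOC)c(CC(=O)O)cc1OCOC | intermediate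
13 | methyl 3-chloro-2-hydroxypropanoate (racemic) | COC(=O)C(O)CCl | starting material
14 | methyl 3-chloro-2-({[2,5-bis(methoxymethoxy)-4-(3-methylbut-2-en-1-yl)phenyl]acetyl}oxy)propanoate (racemic) | CC(C)=CCc1cc(OCOC)c(CC(=O)OC(CCl)C(=O)OC)cc1OCOC | intermediate
15 | methyl 2-({[2,5-bis(methoxymethoxy)-4-(3-methylbut-2-en-1-yl)phenyl]acetyl}oxy)prop-2-enoate | CC(C)=CCc1cc(OCOC)c(CC(=O)OC(=C)C(=O)OC)cc1OCOC | intermediate
16 | methyl (2Z)-2-({[2,5-bis(methoxymethoxy)-4-(3-methylbut-2-en-1-yl)phenyl]acetyl}oxy)-3-[(3R)-3-hydroxy-2,2-dimethyl-3,4-dihydro-2H-chromen-6-yl]prop-2-enoate | CC(C)=CCc1cc(OCOC)c(CC(=O)O/C(=C\c2ccc3c(c2)C[C@@H](O)C(C)(C)O3)C(=O)OC)cc1OCOC | intermediate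
17 | (5Z)-3-[2,5-bis(methoxymethoxy)-4-(3-methylbut-2-en-1-yl)phenyl]-4-hydroxy-5-{[(3R)-3-hydroxy-2,2-dimethyl-3,4-dihydro-2H-chromen-6-yl]methylidene}furan-2(5H)-one | CC(C)=CCc1cc(OCOC)c(C2=C(O)/C(=C/c3ccc4c(c3)C[C@@H](O)C(C)(C)O4)OC2=O)cc1OCOC | intermediate
18 | (5Z)-3-[2,5-dihydroxy-4-(3-methylbut-2-en-1-yl)phenyl]-4-hydroxy-5-{[(3R)-3-hydroxy-2,2-dimethyl-3,4-dihydro-2H-chromen-6-yl]methylidene}furan-2(5H)-one | CC(C)=CCc1cc(O)c(C2=C(O)/C(=C/c3ccc4c(c3)C[C@@H](O)C(C)(C)O4)OC2=O)cc1O | target

**Step count and risks**

Total steps: 10. Longest linear sequence: 7 steps (steps 4 to 10, from 5); the chroman branch (steps 1 to 3) joins at step 9.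

Steps most likely to fail:

Step 9. The activated enol ester may be cleaved or undergo acyl transfer under the basic arylation conditions, ring closure may start before arylation, or carbopalladation of the hindered 1,1-disubstituted olefin may be too slow. The fallback forms the exocyclic double bond by vinylogous aldol condensation instead of arylation; it sets out from 12 and 4 and comes back at 17. Acid 12 is alkylated with methyl bromoacetate (K2CO3, DMF) to methyl 2-({[2,5-bis(methoxymethoxy)-4-(3-methylbut-2-en-1-yl)phenyl]acetyl}oxy)acetate F1. KOt-Bu in DMF closes F1 by Dieckmann condensation to 3-[2,5-bis(methoxymethoxy)-4-(3-methylbut-2-en-1-yl)phenyl]-4-hydroxyfuran-2(5H)-one F2. Iodide 4 is treated with n-BuLi (2.2 equiv, THF, −78 °C) to give the lithium alkoxide aryllithium F3 (not isolated), which DMF and acidic work-up convert into (3R)-3-hydroxy-2,2-dimethyl-3,4-dihydro-2H-chromene-6-carbaldehyde F4. Condensation of F2 with F4 (DBU, MeCN, 60 °C) should then give 17, the Z isomer being expected as the thermodynamic product.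

Step 8. β-Elimination of HCl may stall, or the arylacetate may enolise and self-condense, or the acrylate may polymerise on concentration. The fallback acylates a pyruvate enolate instead of using esterification–elimination; it sets out from 12 and comes back at 15. Acid 12 is converted with 1-chloro-N,N,2-trimethylprop-1-en-1-amine (CH2Cl2, 0 °C, neutral conditions) into [2,5-bis(methoxymethoxy)-4-(3-methylbut-2-en-1-yl)phenyl]acetyl chloride F5. F5 is added to methyl pyruvate and Et3N (cat. DMAP, CH2Cl2, −20 °C) and should give 15 by O-acylation of the pyruvate enolate.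

Step 10. Acid may protonate the prenyl olefin and cyclise it onto the adjacent free phenol, or acetal cleavage may stop at the mono-ether. The fallback exchanges the acetals for silyl ethers under aprotic buffered conditions and then unveils with fluoride; it sets out from 17 and comes back at 18. Et3SiOTf and 2,2'-bipyridyl (CH2Cl2, 0 °C → rt) should convert both aryl MOM ethers into aryl triethylsilyl ethers and silylate both hydroxyl groups, giving the tetrakis(triethylsilyl) ether F6. n-Bu4NF buffered with AcOH (THF, 0 °C, argon) then removes all four silyl groups to give 18 without any acid strong enough to protonate the olefin.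

**Further compounds**

F1 | step 9 | methyl 2-({[2,5-bis(methoxymethoxy)-4-(3-methylbut-2-en-1-yl)phenyl]acetyl}oxy)acetate | CC(C)=CCc1cc(OCOC)c(CC(=O)OCC(=O)OC)cc1OCOC
F2 | step 9 | 3-[2,5-bis(methoxymethoxy)-4-(3-methylbut-2-en-1-yl)phenyl]-4-hydroxyfuran-2(5H)-one | CC(C)=CCc1cc(OCOC)c(C2=C(O)COC2=O)cc1OCOC
F3 | step 9 | lithium (3R)-6-lithio-2,2-dimethyl-3,4-dihydro-2H-chromen-3-olate | [Li]c1ccc2c(c1)C[C@@H](O[Li])C(C)(C)O2
F4 | step 9 | (3R)-3-hydroxy-2,2-dimethyl-3,4-dihydro-2H-chromene-6-carbaldehyde | O=Cc1ccc2c(c1)C[C@@H](O)C(C)(C)O2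
F5 | step 8 | [2,5-bis(methoxymethoxy)-4-(3-methylbut-2-en-1-yl)phenyl]acetyl chloride | CC(C)=CCc1cc(OCOC)c(CC(=O)Cl)cc1OCOC
F6 | step 10 | (5Z)-3-[2,5-bis(triethylsilyloxy)-4-(3-methylbut-2-en-1-yl)phenyl]-4-(triethylsilyloxy)-5-{[(3R)-2,2-dimethyl-3-(triethylsilyloxy)-3,4-dihydro-2H-chromen-6-yl]methylidene}furan-2(5H)-one | CC(C)=CCc1cc(O[Si](CC)(CC)CC)c(C2=C(O[Si](CC)(CC)CC)/C(=C/c3ccc4c(c3)C[C@@H](O[Si](CC)(CC)CC)C(C)(C)O4)OC2=O)cc1O[Si](CC)(CC)CC
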